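The earlier runs and the new flask were generated by integration from invented constants; the scatter is artificial.

A one-step world, L to Z and stop, has Z rising to the charge and staying there, but the epsilon run, which is this very flask followed so far, has Z already at 93.4% after 20.0 min and falling to 45.6% by 300 min.

| flask | L | X | temperature | remark | time |
|---|---|---|---|---|---|
| epsilon | 10 mM | 1 µM | 25 °C | the very flask that is asked about, followed so far |  |
| alpha | 10 mM | 1 µM | 10 °C | run made earlier |  |
| flask | 10 mM | 1.0 µM | 25 °C |  | 8.0 h |

- epsilon (time / min: Z / %): 20.0: 93.4; 60.0: 83.5; 90.0: 77.8; 150: 67.0; 240: 52.1; 300: 45.6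
- alpha (time / min: Z / %): 40.0: 97.2; 120: 96.4; 180: 95.4; 300: 92.1; 480: 87.4; 600: 84.4

(scatter of a reading: 0.5 percentage points)

- Z taken out counts as made
- additions bring no volume worth counting

- noon: at 8.0 h add X, 100% of the amount charged, then wait 8.0 h
- dusk: change nothing and wait 8.0 h more
- summer: at 8.0 h take out 90% of the Z then present, then wait 8.0 h
- winter: at 8.0 h raise the temperature by 10 K, then wait 8.0 h

1. Z, in percent of the L first charged, at 8.0 h
2. which option adds most Z ("none" when 2 percentage points or less is all one gets) (noon / dusk / summer / winter / none)
3. Z present, with what was taken out counted in, in percent of the L first charged, after dusk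
4. Z present, with what was taken out counted in, in percent of the L first charged, after summer

The quantity to carry is the loss constant of Z, the share of itself that Z loses per minute (first-order decay), read as the logarithm of the ratio of the first and last readings over the time between them: 0.00256 min⁻¹, and the inner pair of readings gives 0.00262 min⁻¹. The balance of L then closes the reckoning: X, charged at 0.0100% of L, can hold no share worth counting, so the charge is L left, Z, and what Z has become. Projected back to the start with that constant, the first reading falls short of the charge by 1.69%, an estimate called here the unseen part.

From below, with nothing newly made after the last reading and both end readings moved two scatters towards a steeper fall, the estimate of Z at 8.0 h comes to 27.5%. From above, with both moved towards a flatter fall and the unseen part arriving undamaged at the last moment, the estimate comes to 31.7%. That unseen part is less than the margin, and the alpha run loses Z more slowly at its lower temperature, so my reckoning offers no option a gain above the margin.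

The forecast, “L is converted almost at once and the product is then lost”, gives 28.5%, above the lower end and below the upper end of the bracket, with none as best, 8.3% after dusk and 26.5% after summer.

The flask gives 27.8%, best none, 7.84% after dusk and 25.9% after summer.

    L + X ⇌ D (K = 2800 M⁻¹, k = 1.04 × 10⁶ M⁻¹ s⁻¹, Ea = 25.0 kJ mol⁻¹, ΔH = −21.0 kJ mol⁻¹)
    Z → E (k = 4.46 × 10⁻⁵ s⁻¹, Ea = 106 kJ mol⁻¹)
    D ⇌ X + Z (K = 0.0240 M, k = 482 s⁻¹, Ea = 65.0 kJ mol⁻¹, ΔH = −18.0 kJ mol⁻¹)
    X → Q (k = 4.57 × 10⁻⁶ s⁻¹, Ea = 188 kJ mol⁻¹)
    (constants at 25 °C)

In this flask, of the turnover up to 8.0 h, the passing of L + X into D had half behind it by 0.194 min, and the passing of D into X + Z had 99.1% by 48.0 min, while the passing of Z into E had 65% behind it by 240 min and ran on. At 8.0 h, with L, the limiting reagent, at 0.41%, Z is made at 0.0147 of the rate at which it is used up, each step taken net. The loss constant applied to 27.8% over the further 8.0 h gives 8.14%, beside the 7.84% of dusk.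

For the same flask read at 3.0 h, the loss constant from the first reading gives 62.0%, and the computed Z is 61.3%.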